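**Plan**

1. Numbering (lignan style): oxolane O1–C7(ring B)–C8(CH2OH = C9)–C8′(OH, benzylic C7′H2 to ring C)–C9′; side chain C7″(OH, ring A)–C8″(O–ring B)–C9″.
2. Retrosynthetic cuts, in order: the benzyl, acetonide and silyl groups; the oxolane C8–C8′ bond; the C7–O–C9′ ether; the C7–ring B bond; the C7″–C8″ bond and the ring B O–CH2 bond of an aryloxyacetyl imide.
3. Forward: the side chain is built first on 4-bromo-2-methoxyphenol (Evans aldol, reduction, acetonide). Aryllithium/acrolein and a Sharpless epoxidation then give the C7 carbinol with a C8–C9 epoxide. Etherification with a ring C allyl bromide and ozonolysis give the C8′ ketone. Its silyl enol ether is cyclised by Cp2TiCl to close the only new ring (the oxolane), and two deprotections finish.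
4. Enabling feature: the C8–C8′ bond is flanked by a 1,3-diol (O on C9, O on C8′), and C8′ also carries the benzylic C7′H2. C8 can therefore be a β-titanoxy radical from a C8–C9 epoxide, and C8′=C7′ the silyl enol ether of a benzyl ketone acting as a styrene-type radical acceptor.
5. Stereochemistry: C7″/C8″ come from the (S)-4-benzyloxazolidinone aldol; C7 from the reagent-controlled (D-(−)-diisopropyl tartrate) epoxidation; C8 and C8′ from C7 in the stereoconvergent radical ring closure, which erases the epoxide configuration at C8.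

Key step: step 12

**Route**

Step 1
Reactants: 1 4-bromo-2-methoxyphenol; 2 (S)-4-benzyl-3-(chloroacetyl)oxazolidin-2-one
Product: 3 (S)-4-benzyl-3-[(4-bromo-2-methoxyphenoxy)acetyl]oxazolidin-2-one
Conditions: K2CO3, NaI (cat.), MeCN, 40 °C
Reagents that add atoms: none
Why: Williamson-type SN2 displacement by the phenoxide at the carbonyl-activated primary chloride (Finkelstein assistance by iodide) should be much faster than attack at either imide carbonyl, and no stereocenter is touched.

Step 2
Reactants: 3 (S)-4-benzyl-3-[(4-bromo-2-methoxyphenoxy)acetyl]oxazolidin-2-one; 4 4-(benzyloxy)-3-methoxybenzaldehyde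
Product: 6 (S)-4-benzyl-3-[(2S,3R)-3-[4-(benzyloxy)-3-methoxyphenyl]-2-(4-bromo-2-methoxyphenoxy)-3-hydroxypropanoyl]oxazolidin-2-one, via Z dibutylboron enolate 5 (not isolated)
Conditions: Bu2BOTf, iPr2NEt, CH2Cl2, −78 to 0 °C; then 4, −78 to 0 °C; MeOH, pH 7 buffer, 30% H2O2, 0 °C
Reagents that add atoms: none
Why: Evans syn-aldol reaction, in which the Z boron enolate adds to the aldehyde through a Zimmerman–Traxler chair on the face away from the auxiliary benzyl group, so that C8″ and C7″ are set together as the syn (threo) pair that becomes 7″R,8″R.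

Step 3
Reactants: 6 syn-aldol imide
Product: 7 (1R,2R)-1-[4-(benzyloxy)-3-methoxyphenyl]-2-(4-bromo-2-methoxyphenoxy)propane-1,3-diol
Conditions: LiBH4, MeOH (2 equiv), THF, 0 °C
Reagents that add atoms: none
Why: Reductive cleavage of the exocyclic imide carbonyl by hydride releases the primary alcohol and the auxiliary without touching either stereocenter, the aryl bromide or the benzyl ether.

Step 4
Reactants: 7 threo 1,3-diol
Product: 8 (4R,5R)-4-[4-(benzyloxy)-3-methoxyphenyl]-5-(4-bromo-2-methoxyphenoxy)-2,2-dimethyl-1,3-dioxane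
Conditions: Me2C(OMe)2, PPTS (cat.), CH2Cl2, rt
Reagents that add atoms: 2,2-dimethoxypropane COC(C)(C)OC
Why: Acid-catalysed transketalisation closes a six-membered acetonide over both hydroxyls, masking them for the organolithium, alkoxide and Lewis-acid steps that follow, with no stereocenter involved.

Step 5
Reactants: 8 bromoaryl acetonide; 9 acrolein
Product: 11 1-(4-{[(4R,5R)-4-[4-(benzyloxy)-3-methoxyphenyl]-2,2-dimethyl-1,3-dioxan-5-yl]oxy}-3-methoxyphenyl)prop-2-en-1-ol as both C7 epimers, via aryllithium 10 (not isolated)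
Conditions: n-BuLi, THF, −78 °C; then 9, −78 °C; H2O
Reagents that add atoms: none
Why: Bromine–lithium exchange outruns any deprotonation at −78 °C and the aryllithium adds 1,2 to acrolein; C7 forms without control because the remote side-chain centers cannot bias it, and the epimers are sorted in step 6.

Step 6
Reactants: 11 allylic alcohol (both C7 epimers)
Product: 12 erythro epoxy alcohol (R)-(ring B aryl)[(S)-oxiran-2-yl]methanol carrying the side-chain acetonide
Conditions: Ti(OiPr)4 (0.2 equiv), D-(−)-diisopropyl tartrate (0.3 equiv), t-BuOOH (0.6 equiv), 4 Å molecular sieves, CH2Cl2, −20 °C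
Reagents that add atoms: tert-butyl hydroperoxide CC(C)(C)OO
Why: Sharpless asymmetric epoxidation in its kinetic-resolution mode: with the D-(−)-tartrate only the 7S epimer of 11 (the target's C7 arrangement, named R in 12 because the priorities change) should be epoxidised at a useful rate and with erythro selectivity, so reagent control fixes C7, while the slow 7R epimer stays as the allylic alcohol and is removed by chromatography.

Step 7
Reactants: 1 4-bromo-2-methoxyphenol
Product: 13 1-(benzyloxy)-4-bromo-2-methoxybenzene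
Conditions: BnBr, K2CO3, DMF, rt
Reagents that add atoms: benzyl bromide BrCc1ccccc1
Why: Williamson O-benzylation of the phenol installs the ring C protecting group that is removed in the last step.

Step 8
Reactants: 13 1-(benzyloxy)-4-bromo-2-methoxybenzene; 14 3-bromo-2-(bromomethyl)prop-1-ene
Product: 16 1-(benzyloxy)-4-[2-(bromomethyl)prop-2-en-1-yl]-2-methoxybenzene, via aryl Grignard reagent 15 (not isolated)
Conditions: Mg turnings, THF, rt; then added to 14 (3 equiv), CuI (5 mol %), THF, −30 to 0 °C
Reagents that add atoms: none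
Why: CuI-catalysed allylic substitution of the aryl Grignard reagent on the symmetrical bis-allylic dibromide (the SN2 and SN2′ paths give the same product), with excess dibromide and inverse addition to suppress double arylation.

Step 9
Reactants: 12 erythro epoxy alcohol; 16 ring C allyl bromide
Product: 17 ether of 12 at the C7 oxygen with the 2-{[4-(benzyloxy)-3-methoxyphenyl]methyl}prop-2-en-1-yl group
Conditions: NaH (added last), Bu4NI (cat.), THF/DMF, 0 °C to rt
Reagents that add atoms: none
Why: Williamson etherification of the secondary alkoxide with a reactive allylic bromide, run so that the alkoxide is alkylated as it forms and Payne rearrangement does not compete; C7 and the epoxide are untouched.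

Step 10
Reactants: 17 epoxy allyl ether
Product: 18 1-[4-(benzyloxy)-3-methoxyphenyl]-3-[(R)-(ring B aryl)((S)-oxiran-2-yl)methoxy]propan-2-one
Conditions: O3, CH2Cl2/MeOH, −78 °C, Sudan Red 7B as end-point indicator; then Me2S, −78 °C to rt
Reagents that add atoms: ozone [O-][O+]=O
Why: Ozonolysis (Criegee mechanism) of the only alkene, a 1,1-disubstituted one, with reductive work-up gives the C8′ ketone, the electron-rich arenes reacting far more slowly than the alkene when the end point is respected.

Step 11
Reactants: 18 epoxy ketone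
Product: 20 Z triethylsilyl enol ether ring C–CH=C(OSiEt3)–CH2–O–C7, via lithium Z-enolate 19 (not isolated)
Conditions: LiHMDS added to 18 and Et3SiCl, THF, −78 °C; Et3N-buffered work-up
Reagents that add atoms: chlorotriethylsilane CC[Si](Cl)(CC)CC
Why: Deprotonation on the more acidic benzylic side gives the aryl-conjugated enolate, which is O-silylated in situ (internal quench) before it can attack the epoxide; the double-bond geometry does not matter because C7′ ends as CH2.

Step 12
Reactants: 20 epoxy silyl enol ether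
Product: 23 (7S,8R,8′S)-oxolane with C8′–OSiEt3 and C9–OH bearing the side-chain acetonide and both benzyl ethers, via C8 titanoxyalkyl radical 21 (not isolated), via C7′ benzylic radical 22 (not isolated)
Conditions: Cp2TiCl2 (2.5 equiv), Zn dust, THF, rt (green Cp2TiCl); added slowly to 20 and 1,4-cyclohexadiene (5 equiv) in THF (0.02 M), rt; aq. NaH2PO4
Reagents that add atoms: none
Why: Cp2TiCl, a one-electron donor of trivalent titanium, opens the epoxide by homolysis of the C8–O bond (Nugent–RajanBabu reaction) to the secondary radical 21, which adds to the oxygen-bearing carbon C8′ of the styrene-type enol ether to give the benzylic radical 22, and this is quenched by hydrogen-atom transfer from 1,4-cyclohexadiene before it can be captured as a benzyl–TiCp2Cl species that would lose the silyloxy group. The closest known reaction type is the Cp2TiCl-mediated radical cyclisation of aryl-substituted epoxy cinnamyl ethers to 2-aryl-3-hydroxymethyl-4-benzyl oxolanes. The oxolane closes in the 5-exo-trig mode, since 6-endo attack at the aryl-substituted C7′ is disfavoured by ring size, by substitution and by loss of benzylic stabilisation. C8 is set by the C7 aryl group, which sits pseudo-equatorial in the chair-like transition state and places the CH2O–TiCp2Cl arm trans to it whatever the epoxide configuration was, because 21 is planar at C8 (stereoconvergent). C8′ is set in the same transition state, where the styrenyl terminus C7′ takes the exo position cis to the CH2O–TiCp2Cl arm, so that the silyloxy group ends trans to C9 and cis to the aryl group. The step needs ring closure to outrun reduction of 21 by a second Cp2TiCl and needs face selectivity at C8′; the short oxygen tether, the benzylic radical stabilisation, the low Cp2TiCl concentration and the single resident stereocenter C7 are what secure them.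

Step 13
Reactants: 23 silyl-protected oxolane
Product: 24 target with both phenols as benzyl ethers (free C9, C8′, C7″ and C9″ hydroxyls)
Conditions: AcOH/THF/H2O (3:1:1), 45 °C
Reagents that add atoms: none
Why: Mild aqueous acid hydrolyses the 1,3-dioxane ketal and the tertiary triethylsilyl ether, while acetic acid is too weak to ionise the benzylic C7–O or C7″–O bonds, so no epimerisation is expected.

Step 14
Reactants: 24 bis-benzyl ether
Product: 25 target (7S,8R,8′S,7″R,8″R)
Conditions: H2 (1 atm), 10% Pd/C, EtOAc/MeOH, rt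
Reagents that add atoms: none
Why: Hydrogenolysis under neutral conditions should cleave the two phenolic benzyl ethers much faster than the benzylic oxolane C–O bond or the benzylic alcohol.

**Compound list**

1 | 4-bromo-2-methoxyphenol | COc1cc(Br)ccc1O | starting material
2 | (S)-4-benzyl-3-(chloroacetyl)oxazolidin-2-one | O=C(CCl)N1C(=O)OC[C@@H]1Cc1ccccc1 | starting material
3 | (S)-4-benzyl-3-[(4-bromo-2-methoxyphenoxy)acetyl]oxazolidin-2-one | COc1cc(Br)ccc1OCC(=O)N1C(=O)OC[C@@H]1Cc1ccccc1 | intermediate
4 | 4-(benzyloxy)-3-methoxybenzaldehyde | COc1cc(C=O)ccc1OCc1ccccc1 | starting material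
5 | Z dibutylboron enolate of 3 | COc1cc(Br)ccc1O/C=C(\OB(CCCC)CCCC)N1C(=O)OC[C@@H]1Cc1ccccc1 | intermediate
6 | (S)-4-benzyl-3-[(2S,3R)-3-[4-(benzyloxy)-3-methoxyphenyl]-2-(4-bromo-2-methoxyphenoxy)-3-hydroxypropanoyl]oxazolidin-2-one | COc1cc(Br)ccc1O[C@H](C(=O)N1C(=O)OC[C@@H]1Cc1ccccc1)[C@H](O)c1ccc(OCc2ccccc2)c(OC)c1 | intermediate
7 | (1R,2R)-1-[4-(benzyloxy)-3-methoxyphenyl]-2-(4-bromo-2-methoxyphenoxy)propane-1,3-diol | COc1cc(Br)ccc1O[C@H](CO)[C@H](O)c1ccc(OCc2ccccc2)c(OC)c1 | intermediate
8 | (4R,5R)-4-[4-(benzyloxy)-3-methoxyphenyl]-5-(4-bromo-2-methoxyphenoxy)-2,2-dimethyl-1,3-dioxane | COc1cc(Br)ccc1O[C@H](CO2)[C@H](OC2(C)C)c2ccc(OCc3ccccc3)c(OC)c2 | intermediate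
9 | acrolein (prop-2-enal) | C=CC=O | starting material
10 | aryllithium from 8 (Li in place of Br) | COc1cc([Li])ccc1O[C@H](CO2)[C@H](OC2(C)C)c2ccc(OCc3ccccc3)c(OC)c2 | intermediate
11 | 1-(4-{[(4R,5R)-4-[4-(benzyloxy)-3-methoxyphenyl]-2,2-dimethyl-1,3-dioxan-5-yl]oxy}-3-methoxyphenyl)prop-2-en-1-ol, both C7 epimers | COc1cc(C(O)C=C)ccc1O[C@H](CO2)[C@H](OC2(C)C)c2ccc(OCc3ccccc3)c(OC)c2 | intermediate
12 | erythro epoxy alcohol: (R)-(ring B aryl of 11)[(S)-oxiran-2-yl]methanol | COc1cc([C@@H](O)[C@@H]4CO4)ccc1O[C@H](CO2)[C@H](OC2(C)C)c2ccc(OCc3ccccc3)c(OC)c2 | intermediate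
13 | 1-(benzyloxy)-4-bromo-2-methoxybenzene | COc1cc(Br)ccc1OCc1ccccc1 | intermediate
14 | 3-bromo-2-(bromomethyl)prop-1-ene | C=C(CBr)CBr | starting material
15 | [4-(benzyloxy)-3-methoxyphenyl]magnesium bromide | COc1cc([Mg]Br)ccc1OCc1ccccc1 | intermediate
16 | 1-(benzyloxy)-4-[2-(bromomethyl)prop-2-en-1-yl]-2-methoxybenzene | COc1cc(CC(=C)CBr)ccc1OCc1ccccc1 | intermediate
17 | C7 O-{2-[(4-benzyloxy-3-methoxyphenyl)methyl]prop-2-en-1-yl} ether of 12 | COc1cc([C@@H](OCC(=C)Cc5ccc(OCc6ccccc6)c(OC)c5)[C@@H]4CO4)ccc1O[C@H](CO2)[C@H](OC2(C)C)c2ccc(OCc3ccccc3)c(OC)c2 | intermediate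
18 | 1-[4-(benzyloxy)-3-methoxyphenyl]-3-[(R)-(ring B aryl)((S)-oxiran-2-yl)methoxy]propan-2-one | COc1cc([C@@H](OCC(=O)Cc5ccc(OCc6ccccc6)c(OC)c5)[C@@H]4CO4)ccc1O[C@H](CO2)[C@H](OC2(C)C)c2ccc(OCc3ccccc3)c(OC)c2 | intermediate
19 | lithium Z-enolate of 18 (benzylic side) | COc1cc([C@@H](OCC(/O[Li])=C/c5ccc(OCc6ccccc6)c(OC)c5)[C@@H]4CO4)ccc1O[C@H](CO2)[C@H](OC2(C)C)c2ccc(OCc3ccccc3)c(OC)c2 | intermediate
20 | Z triethylsilyl enol ether of 18 | COc1cc([C@@H](OCC(/O[Si](CC)(CC)CC)=C/c5ccc(OCc6ccccc6)c(OC)c5)[C@@H]4CO4)ccc1O[C@H](CO2)[C@H](OC2(C)C)c2ccc(OCc3ccccc3)c(OC)c2 | intermediate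
21 | C8 radical with C9–O–TiCp2Cl from epoxide opening of 20 | COc1cc([C@@H](OCC(/O[Si](CC)(CC)CC)=C/c5ccc(OCc6ccccc6)c(OC)c5)[CH]CO[Ti](Cl)(C7C=CC=C7)C7C=CC=C7)ccc1O[C@H](CO2)[C@H](OC2(C)C)c2ccc(OCc3ccccc3)c(OC)c2 | intermediate
22 | cyclised C7′ benzylic radical (oxolane closed, C9–O–TiCp2Cl, C8′–OSiEt3) | COc1cc([CH][C@@]2(O[Si](CC)(CC)CC)CO[C@H](c3ccc(O[C@H](CO4)[C@H](OC4(C)C)c4ccc(OCc5ccccc5)c(OC)c4)c(OC)c3)[C@H]2CO[Ti](Cl)(C6C=CC=C6)C6C=CC=C6)ccc1OCc1ccccc1 | intermediate
23 | (7S,8R,8′S)-oxolane: C8′ triethylsilyl ether, C9 alcohol, side-chain acetonide, two benzyl ethers | COc1cc(C[C@@]2(O[Si](CC)(CC)CC)CO[C@H](c3ccc(O[C@H](CO4)[C@H](OC4(C)C)c4ccc(OCc5ccccc5)c(OC)c4)c(OC)c3)[C@H]2CO)ccc1OCc1ccccc1 | intermediate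
24 | target with both phenols as benzyl ethers | COc1cc(C[C@@]2(O)CO[C@H](c3ccc(O[C@H](CO)[C@H](O)c4ccc(OCc5ccccc5)c(OC)c4)c(OC)c3)[C@H]2CO)ccc1OCc1ccccc1 | intermediate
25 | CNP0391650.2, (7S,8R,8′S,7″R,8″R) | COc1cc(C[C@@]2(O)CO[C@H](c3ccc(O[C@H](CO)[C@H](O)c4ccc(O)c(OC)c4)c(OC)c3)[C@H]2CO)ccc1O | target

**Step count and risks**

Total step count: 14. Longest linear sequence: 12 (steps 1–6 and 9–14; steps 7 and 8 make the ring C fragment).

Steps most likely to fail:

Step 12. The open radical may be reduced or deoxygenated before the ring closes, the silyloxy group may be lost by β-elimination if the benzylic radical is captured by Cp2TiCl, or the face selectivity at C8′ may be poor. The fallback sets out from ketone 18 and uses the carbonyl group itself as the acceptor: the known Cp2TiCl-mediated reductive epoxide–ketone cyclisation (excess Cp2TiCl, THF, rt), in which the C8 radical adds to the titanium-bound carbonyl carbon and the alkoxide forms directly. This should give the acetonide-protected oxolane diol F1. Hydrolysis of its acetonide under the conditions of step 13 comes back to the route at 24. The face selectivity at C8′ is less predictable in this mode, so separation of C8′ epimers may be needed.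

Step 6. Oxygen transfer may be sluggish or unselective on this hindered polyether, the new terminal epoxide may be opened by isopropoxide on titanium, or the electron-rich benzylic carbinol may ionise. The fallback sets out from 11 (both epimers) and sets C7 by catalyst-controlled reduction instead. MnO2 (CH2Cl2) should give the aryl vinyl ketone F2. Weitz–Scheffer epoxidation (H2O2, NaOH, MeOH, 0 °C) should give the epoxy ketone F3 as both C8 epimers. Corey–Bakshi–Shibata reduction ((R)-methyl oxazaborolidine, BH3·SMe2, THF, −20 °C) should then return 12 together with its C8 epimer F4. The route is rejoined at 12. F4 need not be removed: it would pass through steps 9 to 11 as the epimeric allyl ether F5, ketone F6 and silyl enol ether F7, and converge on 23 in step 12, where C8 becomes planar.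

Step 9. The epoxy alkoxide may undergo Payne rearrangement, the epoxide may be opened by alkoxide or iodide, or 16 may lose HBr. The fallback sets out from 16 and forms the ether without a stoichiometric alkoxide. Hydrolysis (NaHCO3, aqueous acetone, 50 °C) should give the allylic alcohol F8, and Boc2O/DMAP its tert-butyl carbonate F9. Decarboxylative Tsuji–Trost O-allylation of 12 with F9 (Pd2(dba)3, dppb, THF, 50 °C) comes back to the route at 17; only a catalytic amount of alkoxide is present and the 2-substituted allyl unit is symmetrical, so one regioisomer is expected.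

**Further compounds**

F1 | step 12 | (7S,8R,8′S)-oxolane with free C9 and C8′ hydroxyls, side-chain acetonide and two benzyl ethers | COc1cc(C[C@@]2(O)CO[C@H](c3ccc(O[C@H](CO4)[C@H](OC4(C)C)c4ccc(OCc5ccccc5)c(OC)c4)c(OC)c3)[C@H]2CO)ccc1OCc1ccccc1
F2 | step 6 | aryl vinyl ketone from oxidation of 11 | COc1cc(C(=O)C=C)ccc1O[C@H](CO2)[C@H](OC2(C)C)c2ccc(OCc3ccccc3)c(OC)c2
F3 | step 6 | aryl oxiranyl ketone, both C8 epimers | COc1cc(C(=O)C4CO4)ccc1O[C@H](CO2)[C@H](OC2(C)C)c2ccc(OCc3ccccc3)c(OC)c2
F4 | step 6 | C8 epimer of 12 (threo epoxy alcohol) | COc1cc([C@@H](O)[C@H]4CO4)ccc1O[C@H](CO2)[C@H](OC2(C)C)c2ccc(OCc3ccccc3)c(OC)c2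
F5 | step 6 | C8 epimer of 17 | COc1cc([C@@H](OCC(=C)Cc5ccc(OCc6ccccc6)c(OC)c5)[C@H]4CO4)ccc1O[C@H](CO2)[C@H](OC2(C)C)c2ccc(OCc3ccccc3)c(OC)c2
F6 | step 6 | C8 epimer of 18 | COc1cc([C@@H](OCC(=O)Cc5ccc(OCc6ccccc6)c(OC)c5)[C@H]4CO4)ccc1O[C@H](CO2)[C@H](OC2(C)C)c2ccc(OCc3ccccc3)c(OC)c2
F7 | step 6 | C8 epimer of 20 | COc1cc([C@@H](OCC(/O[Si](CC)(CC)CC)=C/c5ccc(OCc6ccccc6)c(OC)c5)[C@H]4CO4)ccc1O[C@H](CO2)[C@H](OC2(C)C)c2ccc(OCc3ccccc3)c(OC)c2
F8 | step 9 | 2-{[4-(benzyloxy)-3-methoxyphenyl]methyl}prop-2-en-1-ol | COc1cc(CC(=C)CO)ccc1OCc1ccccc1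
F9 | step 9 | tert-butyl 2-{[4-(benzyloxy)-3-methoxyphenyl]methyl}prop-2-en-1-yl carbonate | COc1cc(CC(=C)COC(=O)OC(C)(C)C)ccc1OCc1ccccc1
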